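The route rests on the C9–C10 bond of ring B (labdane numbering; ring B = C5–C10). Ring A with the C5 stereocentre is built first by a chirality-transferring Johnson–Claisen rearrangement. The key step, a hydrogen-atom-transfer-initiated radical cyclisation, then closes ring B last: the C10 radical adds 6-endo to C9 of a Z-enoate that carries an acetate at C7. It exploits the allylic C7=C8–C17 oxygen pattern of ring B: C17 as an ester directs the radical to C9, and loss of the C7 acetate from the C8 enolate leaves the C7=C8 alkene. One operation thus sets C9 and the quaternary C10. The precursor is a monocyclic Morita–Baylis–Hillman-type acetate.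

Key step: step 10

Remark: atom numbers are labdane numbers (ring A = C1–C5 and C10); the acyl group is read as 30-hydroxytriacontanoyl (29 CH2 groups) and the target as the ent-labdane (5R,9S,10R).

Step 1
Reactants: 1 2,4,4-trimethylcyclohex-2-en-1-one
Product: 2 (1S)-2,4,4-trimethylcyclohex-2-en-1-ol
Conditions: (R)-2-methyl-CBS-oxazaborolidine (10 mol %), BH3·SMe2, THF, −20 °C
Reagents that add atoms: none
Why: Corey–Bakshi–Shibata reduction, in which the methyl-substituted alkenyl branch acts as the large group so that the (R)-catalyst should deliver hydride to give the (S)-carbinol, the easily set centre that later controls C5.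

Step 2
Reactants: 2 (1S)-2,4,4-trimethylcyclohex-2-en-1-ol
Product: 4 ethyl [(1R)-2,6,6-trimethylcyclohex-2-en-1-yl]acetate, via mixed ketene acetal 3 (not isolated)
Conditions: MeC(OEt)3, EtCO2H (cat.), 140 °C, EtOH distilled off
Reagents that add atoms: triethyl orthoacetate, CC(OCC)(OCC)OCC
Why: Johnson–Claisen rearrangement, whose suprafacial [3,3] shift should place C6–C7 on C5 on the face of the former C–O bond, so the carbinol configuration is transferred to C5 and the alkene moves to C1=C10.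

Step 3
Reactants: 4 ethyl [(1R)-2,6,6-trimethylcyclohex-2-en-1-yl]acetate
Product: 5 [(1R)-2,6,6-trimethylcyclohex-2-en-1-yl]acetaldehyde
Conditions: i-Bu2AlH (1.05 equiv), CH2Cl2, −78 °C; Rochelle salt work-up
Reagents that add atoms: none
Why: partial ester reduction, which should stop at the aldehyde because the aluminium hemiacetal is stable at −78 °C; the C5 centre is β to the carbonyl and cannot epimerise.

Step 4
Reactants: 6 geranyl acetate
Product: 8 (2E)-3-methyl-6-oxohex-2-en-1-yl acetate, via secondary ozonide 7 (not isolated)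
Conditions: O3 (1 equiv), CH2Cl2, −78 °C; then Me2S, −78 °C to rt
Reagents that add atoms: ozone, [O-][O+]=O
Why: chemoselective ozonolysis, in which the electron-rich distal alkene should react well before the alkene deactivated by the allylic acetate; the aldehyde carbon becomes C9.

Step 5
Reactants: 8 (2E)-3-methyl-6-oxohex-2-en-1-yl acetate
Product: 10 (2E)-3-methylhept-2-en-6-yn-1-ol, via acetoxy alkyne 9 (not isolated)
Conditions: dimethyl (1-diazo-2-oxopropyl)phosphonate, K2CO3, MeOH, 0 °C to rt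
Reagents that add atoms: dimethyl (1-diazo-2-oxopropyl)phosphonate, COP(=O)(OC)C(=[N+]=[N-])C(C)=O
Why: Seyferth–Gilbert homologation with the Ohira–Bestmann reagent should turn the aldehyde into the terminal alkyne (adds C8), and the basic methanol should cleave the acetate in the same flask.

Step 6
Reactants: 10 (2E)-3-methylhept-2-en-6-yn-1-ol
Product: 11 tert-butyl(dimethyl){[(2E)-3-methylhept-2-en-6-yn-1-yl]oxy}silane
Conditions: TBSCl, imidazole, DMF, rt
Reagents that add atoms: tert-butyl(chloro)dimethylsilane, CC(C)(C)[Si](C)(C)Cl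
Why: standard silylation of the primary allylic alcohol, giving a C15 ether that tolerates organolithium and aluminium hydride reagents.

Step 7
Reactants: 11 tert-butyl(dimethyl){[(2E)-3-methylhept-2-en-6-yn-1-yl]oxy}silane
Product: 13 ethyl (6E)-8-{[tert-butyl(dimethyl)silyl]oxy}-6-methyloct-6-en-2-ynoate, via lithium acetylide 12 (not isolated)
Conditions: n-BuLi, THF, −78 °C; then ClCO2Et, −78 °C to 0 °C
Reagents that add atoms: ethyl chloroformate, CCOC(=O)Cl
Why: deprotonation of the terminal alkyne and C-acylation of the acetylide should add C17 at the ester oxidation level.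

Step 8
Reactants: 13 ethyl (6E)-8-{[tert-butyl(dimethyl)silyl]oxy}-6-methyloct-6-en-2-ynoate; 5 [(1R)-2,6,6-trimethylcyclohex-2-en-1-yl]acetaldehyde
Product: 15 ethyl (2Z,6E)-8-{[tert-butyl(dimethyl)silyl]oxy}-2-{1-hydroxy-2-[(1R)-2,6,6-trimethylcyclohex-2-en-1-yl]ethyl}-6-methylocta-2,6-dienoate (both C7 epimers), via vinylalane 14 (not isolated)
Conditions: i-Bu2AlH, N-methylmorpholine N-oxide, THF, 0 °C; then 5, 0 °C to rt
Reagents that add atoms: none
Why: vinylalumination, in which syn-hydroalumination of the ynoate (hydride to C9, aluminium to C8) and aldol-type addition to the aldehyde should give the Z Morita–Baylis–Hillman-type adduct with C11 trans to C7; the C7 carbinol centre is uncontrolled and is lost in step 10.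

Step 9
Reactants: 15 ethyl (2Z,6E)-8-{[tert-butyl(dimethyl)silyl]oxy}-2-{1-hydroxy-2-[(1R)-2,6,6-trimethylcyclohex-2-en-1-yl]ethyl}-6-methylocta-2,6-dienoate
Product: 16 ethyl (2Z,6E)-2-{1-acetoxy-2-[(1R)-2,6,6-trimethylcyclohex-2-en-1-yl]ethyl}-8-{[tert-butyl(dimethyl)silyl]oxy}-6-methylocta-2,6-dienoate
Conditions: Ac2O, pyridine, DMAP (cat.), CH2Cl2, 0 °C
Reagents that add atoms: acetic anhydride, CC(=O)OC(C)=O
Why: routine acetylation of the secondary allylic alcohol installs the leaving group at C7.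

Step 10
Reactants: 16 ethyl (2Z,6E)-2-{1-acetoxy-2-[(1R)-2,6,6-trimethylcyclohex-2-en-1-yl]ethyl}-8-{[tert-butyl(dimethyl)silyl]oxy}-6-methylocta-2,6-dienoate
Product: 18 ethyl (5R,9S,10R)-15-{[tert-butyl(dimethyl)silyl]oxy}labda-7,13E-dien-17-oate, via cyclised acetoxy ester 17 (not isolated)
Conditions: Fe(acac)3 (30 mol %), PhSiH3, EtOH, 60 °C; then DBU, rt
Reagents that add atoms: none
Why: An iron hydride formed from Fe(acac)3 and PhSiH3 should transfer a hydrogen atom to C1 of the ring A alkene, and the tertiary C10 radical should add 6-endo-trig to C9, the β-carbon of the Z-enoate, closing ring B through the C9–C10 bond; the closest known reaction types are the hydrogen-atom-transfer-initiated Giese cyclisation and the radical addition–elimination on Morita–Baylis–Hillman acetates. The C8 α-ester radical is reduced to the enolate, which expels the C7 acetate (E1cB), so the C7=C8 alkene and the C17 ester arise in the same operation, and DBU completes the elimination of any protonated adduct 17. C10 is controlled by the C5 stereocentre: the tether is equatorial on ring A and the chair-like transition state places the C10 methyl axial, giving the trans ring fusion as in radical polyene cyclisations. C9 is controlled by the Z geometry of the enoate, whose C11 substituent lies trans to C7 and so becomes equatorial, cis to the C10 methyl. The step needs 6-endo over 5-exo closure, secured by the ester polarisation and the fully substituted C8, and hydrogen-atom transfer to the ring alkene instead of the C13=C14 alkene, which the allylic silyloxy group deactivates. Both C7 epimers of 16 should converge on 18.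

Step 11
Reactants: 18 ethyl (5R,9S,10R)-15-{[tert-butyl(dimethyl)silyl]oxy}labda-7,13E-dien-17-oate
Product: 19 (5R,9S,10R)-15-{[tert-butyl(dimethyl)silyl]oxy}labda-7,13E-dien-17-ol
Conditions: i-Bu2AlH (2.5 equiv), CH2Cl2, −78 °C to 0 °C
Reagents that add atoms: none
Why: 1,2-reduction of the conjugated ester should give the allylic C17 alcohol without touching the alkenes or the silyl ether.

Step 12
Reactants: 19 (5R,9S,10R)-15-{[tert-butyl(dimethyl)silyl]oxy}labda-7,13E-dien-17-ol
Product: 20 (5R,9S,10R)-15-{[tert-butyl(dimethyl)silyl]oxy}-17-{[tert-butyl(diphenyl)silyl]oxy}labda-7,13E-diene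
Conditions: TBDPSCl, imidazole, DMF, rt
Reagents that add atoms: tert-butyl(chloro)diphenylsilane, CC(C)(C)[Si](Cl)(c1ccccc1)c1ccccc1
Why: silylation of the primary C17 alcohol with a group that outlasts the acid that removes the C15 silyl ether.

Step 13
Reactants: 20 (5R,9S,10R)-15-{[tert-butyl(dimethyl)silyl]oxy}-17-{[tert-butyl(diphenyl)silyl]oxy}labda-7,13E-diene
Product: 21 (5R,9S,10R)-17-{[tert-butyl(diphenyl)silyl]oxy}labda-7,13E-dien-15-ol
Conditions: PPTS, EtOH, rt
Reagents that add atoms: none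
Why: selective desilylation, since acid-catalysed ethanolysis should cleave the primary tert-butyldimethylsilyl ether far faster than the tert-butyldiphenylsilyl ether.

Step 14
Reactants: 22 15-bromopentadecanoic acid
Product: 23 15-bromopentadecan-1-ol
Conditions: BH3·THF, THF, 0 °C to rt
Reagents that add atoms: none
Why: borane reduces the carboxylic acid chemoselectively through its acyloxyborane and leaves the primary bromide.

Step 15
Reactants: 23 15-bromopentadecan-1-ol
Product: 24 [(15-bromopentadecyl)oxy](tert-butyl)diphenylsilane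
Conditions: TBDPSCl, imidazole, CH2Cl2, rt
Reagents that add atoms: tert-butyl(chloro)diphenylsilane, CC(C)(C)[Si](Cl)(c1ccccc1)c1ccccc1
Why: routine silylation, giving an ether that survives Grignard formation.

Step 16
Reactants: 24 [(15-bromopentadecyl)oxy](tert-butyl)diphenylsilane; 22 15-bromopentadecanoic acid
Product: 27 30-{[tert-butyl(diphenyl)silyl]oxy}triacontanoic acid, via Grignard reagent 25 (not isolated), via chloromagnesium carboxylate 26 (not isolated)
Conditions: 24, Mg, THF, reflux; separately 22, MeMgCl (1 equiv), THF, −20 °C; combine, Li2CuCl4 (3 mol %), −20 °C to rt; aq. HCl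
Reagents that add atoms: none
Why: copper-catalysed alkyl–alkyl cross-coupling of a Grignard reagent with a primary bromide should join the two C15 halves, the acid being masked in the flask as its magnesium salt.

Step 17
Reactants: 21 (5R,9S,10R)-17-{[tert-butyl(diphenyl)silyl]oxy}labda-7,13E-dien-15-ol; 27 30-{[tert-butyl(diphenyl)silyl]oxy}triacontanoic acid
Product: 28 (5R,9S,10R)-17-{[tert-butyl(diphenyl)silyl]oxy}labda-7,13E-dien-15-yl 30-{[tert-butyl(diphenyl)silyl]oxy}triacontanoate
Conditions: EDC·HCl, DMAP, CH2Cl2, rt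
Reagents that add atoms: none
Why: Steglich esterification, in which the C15 alcohol is the only free hydroxyl, so acylation should be site-specific.

Step 18
Reactants: 28 (5R,9S,10R)-17-{[tert-butyl(diphenyl)silyl]oxy}labda-7,13E-dien-15-yl 30-{[tert-butyl(diphenyl)silyl]oxy}triacontanoate
Product: 29 (5R,9S,10R)-17-hydroxylabda-7,13E-dien-15-yl 30-hydroxytriacontanoate (CNP0329077.1)
Conditions: HF·pyridine, pyridine, THF, 0 °C to rt
Reagents that add atoms: none
Why: fluoride-mediated desilylation should free both primary alcohols under buffered conditions that leave the allylic ester and the alkenes intact.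

Compound list
1 | 2,4,4-trimethylcyclohex-2-en-1-one | CC1=CC(C)(C)CCC1=O | starting material
2 | (1S)-2,4,4-trimethylcyclohex-2-en-1-ol | O[C@H]1CCC(C)(C)C=C1C | intermediate
3 | 1-ethoxyethenyl (1S)-2,4,4-trimethylcyclohex-2-en-1-yl ether (mixed ketene acetal) | C=C(OCC)O[C@H]1CCC(C)(C)C=C1C | intermediate
4 | ethyl [(1R)-2,6,6-trimethylcyclohex-2-en-1-yl]acetate | CCOC(=O)C[C@H]1C(C)=CCCC1(C)C | intermediate
5 | [(1R)-2,6,6-trimethylcyclohex-2-en-1-yl]acetaldehyde | O=CC[C@H]1C(C)=CCCC1(C)C | intermediate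
6 | geranyl acetate | CC(=O)OC/C=C(\C)CCC=C(C)C | starting material
7 | secondary ozonide of the distal alkene of geranyl acetate | CC(=O)OC/C=C(\C)CCC1OOC(C)(C)O1 | intermediate
8 | (2E)-3-methyl-6-oxohex-2-en-1-yl acetate | CC(=O)OC/C=C(\C)CCC=O | intermediate
9 | (2E)-3-methylhept-2-en-6-yn-1-yl acetate | CC(=O)OC/C=C(\C)CCC#C | intermediate
10 | (2E)-3-methylhept-2-en-6-yn-1-ol | OC/C=C(\C)CCC#C | intermediate
11 | tert-butyl(dimethyl){[(2E)-3-methylhept-2-en-6-yn-1-yl]oxy}silane | CC(C)(C)[Si](C)(C)OC/C=C(\C)CCC#C | intermediate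
12 | lithium acetylide of 11 | [Li]C#CCC/C(C)=C/CO[Si](C)(C)C(C)(C)C | intermediate
13 | ethyl (6E)-8-{[tert-butyl(dimethyl)silyl]oxy}-6-methyloct-6-en-2-ynoate | CCOC(=O)C#CCC/C(C)=C/CO[Si](C)(C)C(C)(C)C | intermediate
14 | ethyl (2E,6E)-2-(diisobutylalumanyl)-8-{[tert-butyl(dimethyl)silyl]oxy}-6-methylocta-2,6-dienoate | CCOC(=O)/C(=C\CC/C(C)=C/CO[Si](C)(C)C(C)(C)C)[Al](CC(C)C)CC(C)C | intermediate
15 | ethyl (2Z,6E)-8-{[tert-butyl(dimethyl)silyl]oxy}-2-{1-hydroxy-2-[(1R)-2,6,6-trimethylcyclohex-2-en-1-yl]ethyl}-6-methylocta-2,6-dienoate (C7 epimers) | CCOC(=O)/C(=C\CC/C(C)=C/CO[Si](C)(C)C(C)(C)C)C(O)C[C@H]1C(C)=CCCC1(C)C | intermediate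
16 | ethyl (2Z,6E)-2-{1-acetoxy-2-[(1R)-2,6,6-trimethylcyclohex-2-en-1-yl]ethyl}-8-{[tert-butyl(dimethyl)silyl]oxy}-6-methylocta-2,6-dienoate (C7 epimers) | CCOC(=O)/C(=C\CC/C(C)=C/CO[Si](C)(C)C(C)(C)C)C(OC(C)=O)C[C@H]1C(C)=CCCC1(C)C | intermediate
17 | ethyl (5R,9R,10S)-7-acetoxy-15-{[tert-butyl(dimethyl)silyl]oxy}labd-13E-en-17-oate (C7 and C8 undefined) | C/C(=C\CO[Si](C)(C)C(C)(C)C)CC[C@@H]1C(C(=O)OCC)C(OC(C)=O)C[C@@H]2C(C)(C)CCC[C@@]12C | intermediate
18 | ethyl (5R,9S,10R)-15-{[tert-butyl(dimethyl)silyl]oxy}labda-7,13E-dien-17-oate | C/C(=C\CO[Si](C)(C)C(C)(C)C)CC[C@@H]1C(C(=O)OCC)=CC[C@@H]2C(C)(C)CCC[C@@]12C | intermediate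
19 | (5R,9S,10R)-15-{[tert-butyl(dimethyl)silyl]oxy}labda-7,13E-dien-17-ol | C/C(=C\CO[Si](C)(C)C(C)(C)C)CC[C@@H]1C(CO)=CC[C@@H]2C(C)(C)CCC[C@@]12C | intermediate
20 | (5R,9S,10R)-15-{[tert-butyl(dimethyl)silyl]oxy}-17-{[tert-butyl(diphenyl)silyl]oxy}labda-7,13E-diene | C/C(=C\CO[Si](C)(C)C(C)(C)C)CC[C@@H]1C(CO[Si](c3ccccc3)(c3ccccc3)C(C)(C)C)=CC[C@@H]2C(C)(C)CCC[C@@]12C | intermediate
21 | (5R,9S,10R)-17-{[tert-butyl(diphenyl)silyl]oxy}labda-7,13E-dien-15-ol | C/C(=C\CO)CC[C@@H]1C(CO[Si](c3ccccc3)(c3ccccc3)C(C)(C)C)=CC[C@@H]2C(C)(C)CCC[C@@]12C | intermediate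
22 | 15-bromopentadecanoic acid | OC(=O)CCCCCCCCCCCCCCBr | starting material
23 | 15-bromopentadecan-1-ol | OCCCCCCCCCCCCCCCBr | intermediate
24 | [(15-bromopentadecyl)oxy](tert-butyl)diphenylsilane | CC(C)(C)[Si](c1ccccc1)(c1ccccc1)OCCCCCCCCCCCCCCCBr | intermediate
25 | (15-{[tert-butyl(diphenyl)silyl]oxy}pentadecyl)magnesium bromide | CC(C)(C)[Si](c1ccccc1)(c1ccccc1)OCCCCCCCCCCCCCCC[Mg]Br | intermediate
26 | chloromagnesium 15-bromopentadecanoate | Cl[Mg]OC(=O)CCCCCCCCCCCCCCBr | intermediate
27 | 30-{[tert-butyl(diphenyl)silyl]oxy}triacontanoic acid | OC(=O)CCCCCCCCCCCCCCCCCCCCCCCCCCCCCO[Si](c1ccccc1)(c1ccccc1)C(C)(C)C | intermediate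
28 | (5R,9S,10R)-17-{[tert-butyl(diphenyl)silyl]oxy}labda-7,13E-dien-15-yl 30-{[tert-butyl(diphenyl)silyl]oxy}triacontanoate | C/C(=C\COC(=O)CCCCCCCCCCCCCCCCCCCCCCCCCCCCCO[Si](c3ccccc3)(c3ccccc3)C(C)(C)C)CC[C@@H]1C(CO[Si](c3ccccc3)(c3ccccc3)C(C)(C)C)=CC[C@@H]2C(C)(C)CCC[C@@]12C | intermediate
29 | (5R,9S,10R)-17-hydroxylabda-7,13E-dien-15-yl 30-hydroxytriacontanoate (CNP0329077.1) | C/C(=C\COC(=O)CCCCCCCCCCCCCCCCCCCCCCCCCCCCCO)CC[C@@H]1C(CO)=CC[C@@H]2C(C)(C)CCC[C@@]12C | target

Total step count: 18. Longest linear sequence: 12 steps (steps 4–13, 17 and 18, from geranyl acetate).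

Steps most likely to fail

Step 10. Hydrogen-atom transfer may go to the side-chain alkene, or be reversible at C10, so that the side chain is reduced or the C5 configuration erodes before the ring closes. The fallback generates the C10 radical from a tertiary alcohol that is introduced while the ring alkene is the only alkene. It sets out from 4: Mukaiyama hydration (Co(acac)2, PhSiH3, O2, i-PrOH) should give ethyl [(1R)-2-hydroxy-2,6,6-trimethylcyclohexyl]acetate F1 as C10 epimers. i-Bu2AlH at −78 °C should give [(1R)-2-hydroxy-2,6,6-trimethylcyclohexyl]acetaldehyde F2, partly as its lactol. Addition of excess vinylalane 14 should give ethyl (2Z,6E)-8-{[tert-butyl(dimethyl)silyl]oxy}-2-{1-hydroxy-2-[(1R)-2-hydroxy-2,6,6-trimethylcyclohexyl]ethyl}-6-methylocta-2,6-dienoate F3. Ac2O and pyridine should acetylate only the secondary hydroxyl to give ethyl (2Z,6E)-2-{1-acetoxy-2-[(1R)-2-hydroxy-2,6,6-trimethylcyclohexyl]ethyl}-8-{[tert-butyl(dimethyl)silyl]oxy}-6-methylocta-2,6-dienoate F4. Methyl chlorooxoacetate, Et3N and DMAP should give the tertiary methyl oxalate of F4 F5, and one equivalent of CsOH the caesium oxalate of F4 F6. Visible-light photoredox catalysis ([Ir(dF(CF3)ppy)2(dtbbpy)]PF6, blue LEDs, DME/DMF, water, 60 °C; then DBU) should release the same C10 radical by double decarboxylation; 6-endo cyclisation, reduction of the C8 radical and loss of acetate bring the route back at 18.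

Step 8. The vinylalane may equilibrate through its aluminium allenolate and lose the Z geometry, or add so slowly to the β-branched aldehyde that simple reduction of 5 competes. The fallback fixes the geometry in an isolable vinyl iodide and couples it under chromium mediation. It sets out from 13: palladium-catalysed syn-hydrostannation (Bu3SnH, Pd(PPh3)4, THF) should give ethyl (2E,6E)-8-{[tert-butyl(dimethyl)silyl]oxy}-6-methyl-2-(tributylstannyl)octa-2,6-dienoate F7. I2 in CH2Cl2 should give, with retention, ethyl (2E,6E)-8-{[tert-butyl(dimethyl)silyl]oxy}-2-iodo-6-methylocta-2,6-dienoate F8. Nozaki–Hiyama–Kishi coupling of F8 with 5 (CrCl2, NiCl2 (cat.), DMF) brings the route back at 15.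

Step 16. Wurtz-type homocoupling of the Grignard reagent and slow cross-coupling of the poorly soluble magnesium carboxylate may leave mixtures of C15 and C30 chains. The fallback joins the two C15 halves by a Wittig reaction. It sets out from 22 and 24: PPh3 in MeCN at reflux should convert 22 into (14-carboxytetradecyl)triphenylphosphonium bromide F9. Kornblum oxidation of 24 (DMSO, NaHCO3, 110 °C) should give 15-{[tert-butyl(diphenyl)silyl]oxy}pentadecanal F10. The ylide of F9 (NaHMDS, 2 equiv, THF, −78 °C to rt) and F10 should give (15Z)-30-{[tert-butyl(diphenyl)silyl]oxy}triacont-15-enoic acid F11. Hydrogenation (H2, Pd/C, EtOAc) brings the route back at 27.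

Further compounds
F1 | step 10 | ethyl [(1R)-2-hydroxy-2,6,6-trimethylcyclohexyl]acetate | CCOC(=O)C[C@H]1C(C)(O)CCCC1(C)C
F2 | step 10 | [(1R)-2-hydroxy-2,6,6-trimethylcyclohexyl]acetaldehyde | O=CC[C@H]1C(C)(O)CCCC1(C)C
F3 | step 10 | ethyl (2Z,6E)-8-{[tert-butyl(dimethyl)silyl]oxy}-2-{1-hydroxy-2-[(1R)-2-hydroxy-2,6,6-trimethylcyclohexyl]ethyl}-6-methylocta-2,6-dienoate | CCOC(=O)/C(=C\CC/C(C)=C/CO[Si](C)(C)C(C)(C)C)C(O)C[C@H]1C(C)(O)CCCC1(C)C
F4 | step 10 | ethyl (2Z,6E)-2-{1-acetoxy-2-[(1R)-2-hydroxy-2,6,6-trimethylcyclohexyl]ethyl}-8-{[tert-butyl(dimethyl)silyl]oxy}-6-methylocta-2,6-dienoate | CCOC(=O)/C(=C\CC/C(C)=C/CO[Si](C)(C)C(C)(C)C)C(OC(C)=O)C[C@H]1C(C)(O)CCCC1(C)C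
F5 | step 10 | tertiary methyl oxalate of F4 | CCOC(=O)/C(=C\CC/C(C)=C/CO[Si](C)(C)C(C)(C)C)C(OC(C)=O)C[C@H]1C(C)(OC(=O)C(=O)OC)CCCC1(C)C
F6 | step 10 | caesium oxalate of F4 | CCOC(=O)/C(=C\CC/C(C)=C/CO[Si](C)(C)C(C)(C)C)C(OC(C)=O)C[C@H]1C(C)(OC(=O)C([O-])=O)CCCC1(C)C.[Cs+]
F7 | step 8 | ethyl (2E,6E)-8-{[tert-butyl(dimethyl)silyl]oxy}-6-methyl-2-(tributylstannyl)octa-2,6-dienoate | CCOC(=O)/C(=C\CC/C(C)=C/CO[Si](C)(C)C(C)(C)C)[Sn](CCCC)(CCCC)CCCC
F8 | step 8 | ethyl (2E,6E)-8-{[tert-butyl(dimethyl)silyl]oxy}-2-iodo-6-methylocta-2,6-dienoate | CCOC(=O)/C(I)=C\CC/C(C)=C/CO[Si](C)(C)C(C)(C)C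
F9 | step 16 | (14-carboxytetradecyl)triphenylphosphonium bromide | OC(=O)CCCCCCCCCCCCCC[P+](c1ccccc1)(c1ccccc1)c1ccccc1.[Br-]
F10 | step 16 | 15-{[tert-butyl(diphenyl)silyl]oxy}pentadecanal | O=CCCCCCCCCCCCCCCO[Si](c1ccccc1)(c1ccccc1)C(C)(C)C
F11 | step 16 | (15Z)-30-{[tert-butyl(diphenyl)silyl]oxy}triacont-15-enoic acid | OC(=O)CCCCCCCCCCCCC/C=C\CCCCCCCCCCCCCCO[Si](c1ccccc1)(c1ccccc1)C(C)(C)C
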